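The numbers in the tables were computed with made-up constants; scatter was added.

G, the reagent that turns X into Z, is not charged: it reaches the first phase by crossing from Q in the second, and X also reacts with Z to give D.

| flask | X | Q | remark | time | volume of the second phase over the first |
|---|---|---|---|---|---|
| maple | 0.13 M | 0.80 M | run made earlier |  |  |
| ash | 0.30 M | 0.80 M | run made earlier |  |  |
| larch | 0.20 M | 1.2 M | run made earlier |  |  |
| flask | 0.20 M | 0.800 M |  | 3.0 h | 2.0 |

| run | time / min | Z / % | X / % |
|---|---|---|---|
| maple | 20.0 | 6.9 | 92.8 |
| maple | 40.0 | 20.9 | 77.7 |
| maple | 50.0 | 29.6 | 69.5 |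
| maple | 80.0 | 51.1 | 45.4 |
| maple | 90.0 | 56.8 | 38.7 |
| maple | 120 | 70.2 | 23.4 |
| ash | 8.00 | 1.7 | 99.1 |
| ash | 15.0 | 3.7 | 95.9 |
| ash | 25.0 | 9.2 | 89.9 |
| ash | 40.0 | 17.9 | 80.0 |
| ash | 60.0 | 29.3 | 66.4 |
| ash | 120 | 55.4 | 29.1 |
| larch | 8.00 | 2.1 | 97.0 |
| larch | 15.0 | 6.1 | 93.5 |
| larch | 30.0 | 19.1 | 80.3 |
| larch | 60.0 | 46.6 | 48.7 |
| larch | 120 | 77.7 | 11.6 |

(scatter of a reading: 0.5 percentage points)

- in percentages every species weighs as the X in it: one D counts as two
- in the second phase: Q; everything else is in the first
- charges count per volume of the first phase; a concentration in a rate is the amount of a species over the volume of its own phase; every rate counts per litre of the first phase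
- the numbers in the tables scatter by 0.5 percentage points (one standard deviation)
- reactions considered so far: G <-> Q; X + G -> Z; X + Z -> D
- the earlier runs hold the two phases in the same ratio of volumes as the flask asked about

- the Z standing at 3.0 h, as a percentage of the X charged
- the change that raises the amount of Z at 3.0 h, in percent of the X charged most ("none" if none brings more than 2 percentage points) (grey / teal / none)
- amount of Z at 3.0 h, in percent of the X charged, after grey

The reckoning below follows the fraction of X left, through the clock L, minus the natural logarithm of that fraction.

1. First instants. c_G starts from zero, so X barely moves: in maple, L climbs at 0.00374 /min over the first 20.0 min.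

2. Middle. As c_G builds, the maple slope reaches 0.0168 /min, faster than at first. X now decays roughly as a pseudo-first-order species. At 120 min, L reads 1.45 in maple and 1.23 in ash. Interpolated on the charge of X, the flask stands at 1.36.

3. End. Larch runs late at 0.0239 /min. Taken as proportional to c_Q, this gives 0.0159 /min for the flask, whose last 60.0 min are reckoned to leave 9.84% of X.

4. Where the X went. The X + Z step shows in the gap that X and Z leave in the readings. At 120 min, the consumed X standing as D, divided by the X charged, reads 0.643 /M in maple and 0.729 /M in ash. Their mean is σ, the D share per molar of charge: 0.686 /M. Z is then the consumed X times (one minus σ times the charge), or 77.8% for the flask.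

5. Changes. Grey is taken here to double the clock. Larch reads σ = 0.605 /M, and extending that trend in c_Q gives Z = 88.6%. Teal is taken to shorten the delay and to leave the level c_G climbs towards, and the choice here is grey.

The forecast gave 77%, grey and 90% after grey, on the ground that “Doubling Q doubles G at every moment”, against the 77.8% reckoned here.

The flask holds 76.7% of Z at 3.0 h, and grey is the better change, with 89.6% of Z, a gain of 13 percentage points against 5.8 points for teal.

G ⇌ Q, rate k1*([G] - [Q]/K1) per volume of the first phase (partition coefficient = 0.790, kL = 0.0110 /min); X + G → Z (k = 0.0780 /M/min); X + Z → D (k = 0.0140 /M/min) At 0.808 h, Z in the flask was made 14.5 times faster than it was used up, each step taken net. With 9.02% of X and 14.3% of D standing at 3.00 h, the flask's own σ is 0.785 /M. The neighbouring flask charged with 0.80 M of X has 26.7% of X left at 3.00 h, so the carried σ gives 33.1% of Z, and that flask holds 32.0%.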